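**Retrosynthetic overview**

1. Numbering: C1–C12 for the terpenoid part (C3 ε-lactone carbonyl, C8 spiro carbon, C11 and C12 the CH2 groups on C9 and C8); C1'–C8' for the bicyclo[2.2.2]octane/γ-lactone part (C1' lactone α-CH, C2' CHOH, C3' methyl-bearing bridgehead, C4' ketone, C5' methyl-bearing carbon bonded to C11, C6' bridgehead bearing C8'H2–O, C7' lactone carbonyl).
2. Last step: C2'–OH from C2'–SiMe2Ph with retention. Before it, the key step makes C3'–C2', C1'–C6' and C5'–C11 in one flask from a spiro-dienone (ring A, ring B, cyclohexadienone C8/C12/C3'/C4'/C5'/C6') carrying a (Z)-β-silyl acrylate on C8'–O and an iodide on C11: hydride to C12, dienolate, double Michael addition, enolate alkylation.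
3. Enabling feature: in the cyclohexanone ring C3'–C4'(=O)–C5'–C6'–C1'–C2' the lactone carbonyl C7' sits on C1', 1,4 to the C4' ketone (retron of an enolate–acrylate [4+2]); both α-carbons C3' and C5' are fully substituted; the lactone CH2–O (C8') on C6' is a built-in tether.
4. Spiro-dienone: ring B by para-alkylation of a 2,6-dimethylphenoxide (C8–C7, dearomatisation); ring A by ring-closing metathesis (C1=C2) after opening a temporary γ-lactone (C1/C4–O); C9–C10 by iridium-catalysed branched allylic alkylation of that γ-lactone with an aryl allyl carbonate.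
5. The γ-lactone (C1, C4–C7, C10) comes from (R)-α-terpineol by oxidative cleavage of its ring C=C, which keeps C5. Ring order: temporary γ-lactone, ring A, ring B, then cyclohexanone ring of the bicyclooctane + γ-lactone + cyclopentane together.

Key step: step 25

Remark: 8 is taken as a catalogue compound, and in step 14 the usual facial model of this catalyst class is assumed for C9; the mirror-image ligand would be used otherwise.

**Route**

Step 1
Reactants: 1 (R)-(+)-α-terpineol
Product: 3 (R)-4-(2,2-dimethyl-5-oxotetrahydrofuran-3-yl)butan-2-one, via hydroxy keto acid 2 (not isolated)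
Conditions: RuCl3·xH2O (2 mol %), NaIO4 (4 equiv), EtOAc/MeCN/H2O, 23 °C; acidic work-up
Reagents that add atoms: sodium periodate, [Na+].[O-]I(=O)(=O)=O
Why: Ruthenium tetroxide-type oxidative cleavage of the trisubstituted ring alkene should give the methyl ketone and the acid, and γ-hydroxy acid 2 should lactonise on work-up; the C–C cleavage keeps the only stereocentre of 1, which becomes C5.

Step 2
Reactants: 3 keto lactone
Product: 4 2-[(3R)-2,2-dimethyl-5-oxotetrahydrofuran-3-yl]ethyl acetate
Conditions: mCPBA, CF3CO2H (cat.), CH2Cl2, 0 to 23 °C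
Reagents that add atoms: 3-chloroperbenzoic acid, OOC(=O)c1cccc(Cl)c1
Why: Baeyer–Villiger oxidation in which the primary alkyl group should migrate in preference to methyl, so the C6–C7 chain ends as its acetate; the γ-lactone is inert to the peracid.

Step 3
Reactants: 4 acetate
Product: 5 (R)-4-(2-hydroxyethyl)-5,5-dimethyldihydrofuran-2(3H)-one
Conditions: K2CO3 (cat.), MeOH, 0 °C; dilute HCl work-up
Reagents that add atoms: none
Why: Base-catalysed transesterification removes the acetate; any methanolysis of the γ-lactone is reversed on acidification because the tertiary γ-hydroxy ester recloses.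

Step 4
Reactants: 5 alcohol
Product: 6 (R)-5,5-dimethyl-4-[2-(triethylsilyloxy)ethyl]dihydrofuran-2(3H)-one
Conditions: Et3SiCl, imidazole, CH2Cl2, 0 °C
Reagents that add atoms: chlorotriethylsilane, CC[Si](CC)(CC)Cl
Why: Silylation of the primary alcohol; the triethylsilyl ether survives the enolate, hydride and ylide steps and can later be removed beside the tert-butyldimethylsilyl ethers.

Step 5
Reactants: 6 silyl ether lactone
Product: 7 (3R,4R)-3,5,5-trimethyl-4-[2-(triethylsilyloxy)ethyl]dihydrofuran-2(3H)-one (3,4-trans)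
Conditions: LiN(i-Pr)2, THF, −78 °C; MeI
Reagents that add atoms: iodomethane, CI
Why: Alkylation of the lactone lithium enolate should occur anti to the C5 side chain; this centre is provisional because the carbon is planarised again in step 14.

Step 6
Reactants: 8 3-hydroxy-2,4-dimethylbenzoic acid
Product: 9 3-(hydroxymethyl)-2,6-dimethylphenol
Conditions: BH3·SMe2, THF, 0 to 65 °C; MeOH quench
Reagents that add atoms: none
Why: Borane should reduce the carboxylic acid chemoselectively to the benzylic alcohol (future C8').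

Step 7
Reactants: 9 diol
Product: 10 4-bromo-3-(hydroxymethyl)-2,6-dimethylphenol
Conditions: NBS, MeCN, 0 °C
Reagents that add atoms: N-bromosuccinimide, O=C1CCC(=O)N1Br
Why: Electrophilic aromatic bromination para to the hydroxyl group, the only activated free position (the future C8).

Step 8
Reactants: 10 bromophenol
Product: 11 1-bromo-4-(tert-butyldimethylsilyloxy)-2-[(tert-butyldimethylsilyloxy)methyl]-3,5-dimethylbenzene
Conditions: t-BuMe2SiCl (2.5 equiv), imidazole, DMF, 23 °C
Reagents that add atoms: tert-butyldimethylsilyl chloride, CC(C)(C)[Si](C)(C)Cl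
Why: Silylation of the phenol and the primary alcohol; both groups are removed together by fluoride in step 21.

Step 9
Reactants: 11 aryl bromide; 12 methyl acrylate
Product: 13 methyl (E)-3-aryl acrylate (aryl = 4-silyloxy-2-silyloxymethyl-3,5-dimethylphenyl)
Conditions: Pd2(dba)3 (1.5 mol %), P(t-Bu)3 (6 mol %), Cy2NMe, dioxane, 80 °C
Reagents that add atoms: none
Why: Mizoroki–Heck reaction under bulky-phosphine conditions, suited to hindered electron-rich aryl bromides, should give the (E)-cinnamate.

Step 10
Reactants: 13 cinnamate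
Product: 14 (E)-3-aryl prop-2-en-1-ol
Conditions: i-Bu2AlH (2.2 equiv), CH2Cl2, −78 °C; aqueous potassium sodium tartrate
Reagents that add atoms: none
Why: 1,2-Reduction of the enoate to the (E)-allylic alcohol leaves the silyl ethers untouched.

Step 11
Reactants: 14 allylic alcohol
Product: 15 (E)-3-aryl allyl methyl carbonate
Conditions: ClCO2Me, pyridine, CH2Cl2, 0 °C
Reagents that add atoms: methyl chloroformate, COC(=O)Cl
Why: Acylation gives the allylic carbonate that the iridium catalyst ionises in step 14.

Step 12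
Reactants: 16 ethynyl(dimethyl)phenylsilane
Product: 17 3-[dimethyl(phenyl)silyl]propiolic acid
Conditions: n-BuLi, THF, −78 °C; CO2; aqueous HCl
Reagents that add atoms: carbon dioxide, O=C=O
Why: Deprotonation of the terminal alkyne and carboxylation of the acetylide.

Step 13
Reactants: 17 alkynoic acid
Product: 18 (Z)-3-[dimethyl(phenyl)silyl]acrylic acid
Conditions: H2 (1 atm), Pd/CaCO3 poisoned with Pb(OAc)2 (Lindlar catalyst), quinoline, EtOAc, 23 °C
Reagents that add atoms: none
Why: Syn semi-hydrogenation should give the (Z)-alkene, the geometry that later places silicon (the masked C2' hydroxyl) syn to the lactone carbonyl.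

Step 14
Reactants: 7 methyl lactone; 15 allyl carbonate
Product: 20 (3R,4R)-3-[(1R)-1-arylprop-2-enyl]-3,5,5-trimethyl-4-[2-(triethylsilyloxy)ethyl]dihydrofuran-2(3H)-one, via silyl ketene acetal 19 (not isolated)
Conditions: LiN(i-Pr)2, Me3SiCl, THF, −78 °C; then 15, [Ir(cod)Cl]2 (2 mol %), (Ra,R,R)-BINOL-derived N,N-bis[1-(2-methoxyphenyl)ethyl]phosphoramidite (4 mol %, pre-activated with n-PrNH2), THF, 35 °C
Reagents that add atoms: none
Why: Iridium-catalysed branched-selective asymmetric allylic alkylation of a silyl ketene acetal, in which methoxide released from the carbonate unmasks the enolate; C9 is set by the chiral ligand (catalyst control) and C10 by attack anti to the C5 side chain of the lactone (substrate control), so methyl ends cis and C9 trans to C6.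

Step 15
Reactants: 20 allylated lactone
Product: 21 lactol (anomeric mixture)
Conditions: i-Bu2AlH (1.2 equiv), CH2Cl2, −78 °C
Reagents that add atoms: none
Why: Partial reduction of the γ-lactone at low temperature gives the lactol, a masked C1 aldehyde and C4 tertiary alcohol.

Step 16
Reactants: 21 lactol
Product: 22 tertiary alcohol with vinyl groups on C10 and C9
Conditions: Ph3PCH3Br, KN(SiMe3)2, THF, 0 to 50 °C
Reagents that add atoms: methyltriphenylphosphonium bromide, C[P+](c1ccccc1)(c1ccccc1)c1ccccc1.[Br-]
Why: Wittig methylenation of the open hydroxy aldehyde form of the lactol gives the C1=CH2 group on quaternary C10 and frees the tertiary C4 alcohol.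

Step 17
Reactants: 22 tertiary alcohol
Product: 23 tertiary acrylate
Conditions: n-BuLi, THF, −78 °C; acryloyl chloride, −78 to 0 °C
Reagents that add atoms: acryloyl chloride, C=CC(=O)Cl
Why: O-acylation of the lithium tertiary alkoxide brings in C2 and C3.

Step 18
Reactants: 23 acrylate
Product: 24 ring A lactone (seven-membered (Z)-enoate lactone; C5–H and C10–CH3 trans)
Conditions: second-generation Grubbs catalyst RuCl2(=CHPh)(H2IMes)(PCy3) (5 mol %), toluene (2 mM), 80 °C
Reagents that add atoms: none
Why: Ring-closing metathesis of the acrylate with the C10 vinyl group should close ring A; closure onto the C9 vinyl group would need an eight-membered ring and is expected to be much slower, so that group survives as the masked C11.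

Step 19
Reactants: 24 ring A lactone
Product: 25 primary alcohol at C7
Conditions: PPTS, MeOH/CH2Cl2, 0 °C
Reagents that add atoms: none
Why: Mild acid should cleave the primary triethylsilyl ether selectively, the aryl and benzylic tert-butyldimethylsilyl ethers being far more stable to acid.

Step 20
Reactants: 25 alcohol
Product: 26 primary chloride at C7
Conditions: NCS, PPh3, CH2Cl2, 0 to 23 °C
Reagents that add atoms: N-chlorosuccinimide, O=C1CCC(=O)N1Cl
Why: Appel-type chlorination installs the C7 leaving group only now, after the C4 alkoxide (which would displace it to a tetrahydrofuran) is locked in ring A.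

Step 21
Reactants: 26 chloride
Product: 28 spiro-dienone alcohol (ring B closed; 5α-H and 10β-CH3 with 9β-H; at C8, C12 is β and C6' is α), via tetrabutylammonium phenoxide 27 (not isolated)
Conditions: Bu4NF·3H2O (2.5 equiv), NaI (0.2 equiv), THF/DMF, 0 to 60 °C
Reagents that add atoms: none
Why: Fluoride cleaves both silyl ethers and phenoxide 27 should alkylate at its para carbon (6-exo-tet dearomatising spirocyclisation; the ortho positions are methyl-blocked and oxygen cannot reach C7); C8 is set by a chair transition state in which the substituted ortho carbon C6' is equatorial, anti to C10 and away from the axial C10 methyl.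

Step 22
Reactants: 28 spiro-dienone alcohol; 18 (Z)-silyl acrylic acid
Product: 29 (Z)-3-silylacrylate ester of 28
Conditions: DCC, DMAP (5 mol %), CH2Cl2, 0 °C
Reagents that add atoms: none
Why: Steglich esterification of the primary allylic alcohol; low temperature and little DMAP should preserve the (Z)-geometry.

Step 23
Reactants: 29 ester
Product: 31 primary alcohol at C11, via aldehyde 30 (not isolated)
Conditions: OsO4 (2 mol %), NaIO4, 2,6-lutidine, dioxane/H2O, 23 °C; extractive work-up; then NaBH4, MeOH/CH2Cl2, −78 to −40 °C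
Reagents that add atoms: sodium periodate, [Na+].[O-]I(=O)(=O)=O (terminal oxidant; oxygen relayed by the osmium catalyst)
Why: Lemieux–Johnson cleavage of the only electron-rich alkene (the C9 vinyl group) gives aldehyde 30, which is reduced at low temperature beside the hindered dienone and the enoates; immediate reduction limits epimerisation at C9.

Step 24
Reactants: 31 alcohol
Product: 32 primary iodide at C11
Conditions: I2, PPh3, imidazole, CH2Cl2, 0 to 23 °C
Reagents that add atoms: iodine, II
Why: Appel-type iodination of the primary alcohol gives the electrophile for the final ring closure.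

Step 25
Reactants: 32 iodide
Product: 35 cage silane (andilesin A with SiMe2Ph in place of the C2' hydroxyl), via lithium dienolate 33 (not isolated), via bicyclic lithium enolate 34 (not isolated)
Conditions: LiBH(s-Bu)3 (1.05 equiv), THF, −78 °C; warm to 23 °C; then DMPU, 50 °C
Reagents that add atoms: none
Why: Proposed new method: LiBH(s-Bu)3 should deliver hydride in the 1,4-sense to C12, the only hydrogen-bearing β-carbon of the cross-conjugated dienone, giving lithium dienolate 33 regiospecifically; this 2-oxido diene then adds to the tethered (Z)-β-silyl acrylate in an oxyanion-accelerated asynchronous [4+2] process (Michael addition C3' to C2', then C1' to C6'), and the resulting C4'=C5' enolate 34 is alkylated by C11–I; the closest known reaction types are the intramolecular double Michael reaction of cyclohexenone dienolates with tethered acrylates to bicyclo[2.2.2]octanones, reductive enolate generation with trialkylborohydrides and Michael-initiated ring closure onto alkyl halides, merged here in one flask. The cyclohexanone ring C3'–C4'–C5'–C6'–C1'–C2' closes as a formal six-membered [4+2] annulation, the γ-lactone as a 5-exo-trig Michael closure onto C6', and the cyclopentane C8–C9–C11–C5'–C6' as a 5-exo-tet (enolexo) alkylation. C3' and C6' are set by addition to the dienolate face syn to C7H2 and anti to the bulkier C9; C1' by the endo orientation of the ester carbonyl (lithium bridging it to the enolate oxygen, C7H2 disfavouring the exo mode); C2' by suprafacial addition across the (Z)-alkene, so silicon ends syn to C7' and to the C4' bridge; C5' by the tether, since C11 reaches only the enolate face anti to the new C1'–C2' bridge. The step needs hydride delivery to the dienone in the presence of the ring A enoate, the silyl acrylate and the iodide, which the much higher electrophilicity of the cross-conjugated dienone at −78 °C should secure. It also needs alkylation at C5' and not at C3', which the trans-diaxial relation of C11 and C12 on ring B secures.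

Step 26
Reactants: 35 cage silane
Product: 36 andilesin A
Conditions: Hg(OAc)2 (1.5 equiv), AcOOH (32% in AcOH), AcOH, 23 °C
Reagents that add atoms: peracetic acid, CC(=O)OO
Why: Fleming–Tamao oxidation (mercuridesilylation of the phenyl group, then peracid-induced shift of C2' from silicon to oxygen with retention) should place the hydroxyl syn to the C4' ketone bridge and to C7'; the electron-poor ring A alkene and the hindered ketone should not react with peracetic acid at 23 °C.

**Compound list**

1 | (R)-(+)-α-terpineol | CC1=CC[C@@H](CC1)C(C)(C)O | starting material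
2 | (R)-3-(2-hydroxypropan-2-yl)-6-oxoheptanoic acid | CC(=O)CC[C@H](CC(=O)O)C(C)(C)O | intermediate
3 | (R)-4-(2,2-dimethyl-5-oxotetrahydrofuran-3-yl)butan-2-one | CC(=O)CC[C@@H]1CC(=O)OC1(C)C | intermediate
4 | 2-[(3R)-2,2-dimethyl-5-oxotetrahydrofuran-3-yl]ethyl acetate | CC(=O)OCC[C@@H]1CC(=O)OC1(C)C | intermediate
5 | (R)-4-(2-hydroxyethyl)-5,5-dimethyldihydrofuran-2(3H)-one | OCC[C@@H]1CC(=O)OC1(C)C | intermediate
6 | (R)-5,5-dimethyl-4-[2-(triethylsilyloxy)ethyl]dihydrofuran-2(3H)-one | CC[Si](CC)(CC)OCC[C@@H]1CC(=O)OC1(C)C | intermediate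
7 | (3R,4R)-3,5,5-trimethyl-4-[2-(triethylsilyloxy)ethyl]dihydrofuran-2(3H)-one | C[C@H]1C(=O)OC(C)(C)[C@@H]1CCO[Si](CC)(CC)CC | intermediate
8 | 3-hydroxy-2,4-dimethylbenzoic acid | Cc1ccc(C(=O)O)c(C)c1O | starting material
9 | 3-(hydroxymethyl)-2,6-dimethylphenol | Cc1ccc(CO)c(C)c1O | intermediate
10 | 4-bromo-3-(hydroxymethyl)-2,6-dimethylphenol | Cc1cc(Br)c(CO)c(C)c1O | intermediate
11 | 1-bromo-4-(tert-butyldimethylsilyloxy)-2-[(tert-butyldimethylsilyloxy)methyl]-3,5-dimethylbenzene | Cc1cc(Br)c(CO[Si](C)(C)C(C)(C)C)c(C)c1O[Si](C)(C)C(C)(C)C | intermediate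
12 | methyl acrylate | C=CC(=O)OC | starting material
13 | methyl (E)-3-[4-(tert-butyldimethylsilyloxy)-2-[(tert-butyldimethylsilyloxy)methyl]-3,5-dimethylphenyl]acrylate | COC(=O)/C=C/c1cc(C)c(O[Si](C)(C)C(C)(C)C)c(C)c1CO[Si](C)(C)C(C)(C)C | intermediate
14 | (E)-3-aryl prop-2-en-1-ol (aryl as in 13) | OC/C=C/c1cc(C)c(O[Si](C)(C)C(C)(C)C)c(C)c1CO[Si](C)(C)C(C)(C)C | intermediate
15 | (E)-3-aryl allyl methyl carbonate (aryl as in 13) | COC(=O)OC/C=C/c1cc(C)c(O[Si](C)(C)C(C)(C)C)c(C)c1CO[Si](C)(C)C(C)(C)C | intermediate
16 | ethynyl(dimethyl)phenylsilane | C#C[Si](C)(C)c1ccccc1 | starting material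
17 | 3-[dimethyl(phenyl)silyl]propiolic acid | OC(=O)C#C[Si](C)(C)c1ccccc1 | intermediate
18 | (Z)-3-[dimethyl(phenyl)silyl]acrylic acid | OC(=O)/C=C\[Si](C)(C)c1ccccc1 | intermediate
19 | trimethylsilyl ketene acetal of 7 (C5 as in 7) | CC1=C(O[Si](C)(C)C)OC(C)(C)[C@@H]1CCO[Si](CC)(CC)CC | intermediate
20 | (3R,4R)-3-[(1R)-1-arylprop-2-enyl]-3,5,5-trimethyl-4-[2-(triethylsilyloxy)ethyl]dihydrofuran-2(3H)-one (C10 methyl cis to the C6 chain) | C=C[C@H](c1cc(C)c(O[Si](C)(C)C(C)(C)C)c(C)c1CO[Si](C)(C)C(C)(C)C)[C@@]1(C)C(=O)OC(C)(C)[C@@H]1CCO[Si](CC)(CC)CC | intermediate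
21 | lactol of 20 (anomeric mixture) | C=C[C@H](c1cc(C)c(O[Si](C)(C)C(C)(C)C)c(C)c1CO[Si](C)(C)C(C)(C)C)[C@@]1(C)C(O)OC(C)(C)[C@@H]1CCO[Si](CC)(CC)CC | intermediate
22 | tertiary alcohol with C10 vinyl and C9 vinyl groups (C5, C9, C10 as in 20) | C=C[C@H](c1cc(C)c(O[Si](C)(C)C(C)(C)C)c(C)c1CO[Si](C)(C)C(C)(C)C)[C@@](C)(C=C)[C@@H](CCO[Si](CC)(CC)CC)C(C)(C)O | intermediate
23 | acrylate of 22 | C=C[C@H](c1cc(C)c(O[Si](C)(C)C(C)(C)C)c(C)c1CO[Si](C)(C)C(C)(C)C)[C@@](C)(C=C)[C@@H](CCO[Si](CC)(CC)CC)C(C)(C)OC(=O)C=C | intermediate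
24 | ring A lactone with C7 triethylsilyl ether (C5–H and C10–CH3 trans) | C=C[C@H](c1cc(C)c(O[Si](C)(C)C(C)(C)C)c(C)c1CO[Si](C)(C)C(C)(C)C)[C@@]1(C)C=CC(=O)OC(C)(C)[C@@H]1CCO[Si](CC)(CC)CC | intermediate
25 | ring A lactone with C7 alcohol | C=C[C@H](c1cc(C)c(O[Si](C)(C)C(C)(C)C)c(C)c1CO[Si](C)(C)C(C)(C)C)[C@@]1(C)C=CC(=O)OC(C)(C)[C@@H]1CCO | intermediate
26 | ring A lactone with C7 chloride | C=C[C@H](c1cc(C)c(O[Si](C)(C)C(C)(C)C)c(C)c1CO[Si](C)(C)C(C)(C)C)[C@@]1(C)C=CC(=O)OC(C)(C)[C@@H]1CCCl | intermediate
27 | tetrabutylammonium phenoxide of desilylated 26 | CCCC[N+](CCCC)(CCCC)CCCC.C=C[C@H](c1cc(C)c([O-])c(C)c1CO)[C@@]1(C)C=CC(=O)OC(C)(C)[C@@H]1CCCl | intermediate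
28 | spiro-dienone alcohol (5α-H, 10β-CH3, 9β-H with 9α-vinyl; at C8, C12 β and C6' α) | OCC1=C(C)C(=O)C(C)=C[C@]13CC[C@H]2C(C)(C)OC(=O)C=C[C@]2(C)[C@@H]3C=C | intermediate
29 | (Z)-3-[dimethyl(phenyl)silyl]acrylate of 28 | C[Si](C)(c1ccccc1)/C=C\C(=O)OCC1=C(C)C(=O)C(C)=C[C@]13CC[C@H]2C(C)(C)OC(=O)C=C[C@]2(C)[C@@H]3C=C | intermediate
30 | C11 aldehyde from 29 | C[Si](C)(c1ccccc1)/C=C\C(=O)OCC1=C(C)C(=O)C(C)=C[C@]13CC[C@H]2C(C)(C)OC(=O)C=C[C@]2(C)[C@@H]3C=O | intermediate
31 | C11 alcohol | C[Si](C)(c1ccccc1)/C=C\C(=O)OCC1=C(C)C(=O)C(C)=C[C@]13CC[C@H]2C(C)(C)OC(=O)C=C[C@]2(C)[C@@H]3CO | intermediate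
32 | C11 iodide (key-step precursor) | C[Si](C)(c1ccccc1)/C=C\C(=O)OCC1=C(C)C(=O)C(C)=C[C@]13CC[C@H]2C(C)(C)OC(=O)C=C[C@]2(C)[C@@H]3CI | intermediate
33 | cross-conjugated lithium dienolate (C3'=C4'–OLi, C5'=C6') | C[Si](C)(c1ccccc1)/C=C\C(=O)OCC1=C(C)C(O[Li])=C(C)C[C@]13CC[C@H]2C(C)(C)OC(=O)C=C[C@]2(C)[C@@H]3CI | intermediate
34 | bicyclo[2.2.2]octene lithium enolate (C4'=C5') with γ-lactone closed and C11–I intact | CC1(C)OC(=O)C=C[C@@]2(C)[C@H]1CC[C@]3(C[C@]4(C)C(O[Li])=C(C)[C@]35COC(=O)[C@H]5[C@H]4[Si](C)(C)c6ccccc6)[C@H]2CI | intermediate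
35 | cage silane (andilesin A skeleton with SiMe2Ph at C2', all other centres as in the target) | CC1(C)OC(=O)C=C[C@@]2(C)[C@H]1CC[C@]13C[C@]4(C)C(=O)[C@](C)(C[C@@H]21)[C@]31COC(=O)[C@H]1[C@H]4[Si](C)(C)c1ccccc1 | intermediate
36 | andilesin A | CC1(C)OC(=O)C=C[C@@]2(C)[C@H]1CC[C@]13C[C@]4(C)C(=O)[C@](C)(C[C@@H]21)[C@]31COC(=O)[C@H]1[C@H]4O | target

**Count and risks**

Total step count: 26. Longest linear sequence: 19 steps (steps 6–11, then 14–26).

Steps most likely to fail:

1. Step 25 (the step labelled as a proposed new method). The dienolate may add to the ester carbonyl instead of the hindered silyl-bearing alkene carbon, the facial preference may be poor, or the sequence may stall before the alkylation. The fallback sets out from 32 and comes back at 35. The conjugate reduction would be stopped at the enolate stage by silylation (LiBH(s-Bu)3, then t-BuMe2SiCl and DMPU) to give the 2-silyloxy diene F1. A thermal intramolecular Diels–Alder reaction of this neutral diene (toluene, 170 °C, sealed tube) would give the bicyclo[2.2.2]octene silyl enol ether F2. MeLi would then release lithium enolate 34 regiospecifically, which closes the cyclopentane by alkylation to give 35.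

2. Step 14. Attack may occur at the unsubstituted allyl terminus, or diastereoselection may be poor, because the aryl group is ortho-substituted and the nucleophile is fully substituted. The fallback sets out from 11 and 7 and comes back at 20. Bromine–lithium exchange on 11 (t-BuLi) and formylation with DMF would give the aryl aldehyde F3, and Henry condensation with nitromethane the (E)-nitroalkene F4. Michael addition of the lithium enolate of 7, again anti to the C5 side chain, would give the nitro lactone F5; C9 epimers would be separated, or the sense steered with a chiral Lewis acid in the silyl ketene acetal variant. A Nef reaction (KOt-Bu, then O3 at −78 °C) would give the aldehyde lactone F6, and Wittig methylenation would give 20.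

3. Step 18. The ruthenium carbene may load on the C9 vinyl group, leading to oligomerisation or closure to the eight-membered lactone. The fallback sets out from 22 and comes back at 24. Alcohol 22 would be acylated with (2E)-octa-2,7-dienoyl chloride to give the relay ester F7. Ruthenium then enters at the remote terminal alkene, expels cyclopentene and arrives as the enoate carbene at C2, from where closure onto the adjacent C10 vinyl group is the shortest path.

**Further compounds**

F1 | step 25 | tert-butyldimethylsilyl dienol ether of 32 (2-silyloxy diene) | C[Si](C)(c1ccccc1)/C=C\C(=O)OCC1=C(C)C(O[Si](C)(C)C(C)(C)C)=C(C)C[C@]13CC[C@H]2C(C)(C)OC(=O)C=C[C@]2(C)[C@@H]3CI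
F2 | step 25 | bicyclo[2.2.2]octene silyl enol ether (Diels–Alder adduct) | CC1(C)OC(=O)C=C[C@@]2(C)[C@H]1CC[C@]3(C[C@]4(C)C(O[Si](C)(C)C(C)(C)C)=C(C)[C@]35COC(=O)[C@H]5[C@H]4[Si](C)(C)c6ccccc6)[C@H]2CI
F3 | step 14 | 4-(tert-butyldimethylsilyloxy)-2-[(tert-butyldimethylsilyloxy)methyl]-3,5-dimethylbenzaldehyde | O=Cc1cc(C)c(O[Si](C)(C)C(C)(C)C)c(C)c1CO[Si](C)(C)C(C)(C)C
F4 | step 14 | (E)-2-aryl-1-nitroethene | O=[N+]([O-])/C=C/c1cc(C)c(O[Si](C)(C)C(C)(C)C)c(C)c1CO[Si](C)(C)C(C)(C)C
F5 | step 14 | nitro lactone (Michael adduct; C9 and C10 as in 20) | O=[N+]([O-])C[C@H](c1cc(C)c(O[Si](C)(C)C(C)(C)C)c(C)c1CO[Si](C)(C)C(C)(C)C)[C@@]1(C)C(=O)OC(C)(C)[C@@H]1CCO[Si](CC)(CC)CC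
F6 | step 14 | aldehyde lactone (Nef product) | O=C[C@H](c1cc(C)c(O[Si](C)(C)C(C)(C)C)c(C)c1CO[Si](C)(C)C(C)(C)C)[C@@]1(C)C(=O)OC(C)(C)[C@@H]1CCO[Si](CC)(CC)CC
F7 | step 18 | (2E)-octa-2,7-dienoate relay ester of 22 | C=C[C@H](c1cc(C)c(O[Si](C)(C)C(C)(C)C)c(C)c1CO[Si](C)(C)C(C)(C)C)[C@@](C)(C=C)[C@@H](CCO[Si](CC)(CC)CC)C(C)(C)OC(=O)/C=C/CCCC=C
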